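**Retrosynthetic overview**
- The last disconnection is global O-debenzylation. Before it, ring C of the flavanone unit is closed by an annulation that forms the O1–C8a aryl ether bond and the C4–C4a bond in one operation, joining ring A (as 3,5-bis(benzyloxy)benzyne) to an (S)-β-hydroxy morpholine amide.
- Enabling feature: O1 (on C2) and the C4 carbonyl carbon are 1,3-related along C2–C3–C4 and end on the neighbouring ring-A carbons C8a and C4a, and the C5 oxygen sits ortho to C4a. A β-oxido amide can therefore bridge the two carbons of a 3,5-dioxygenated benzyne, with the C5 oxygen fixing the regiochemistry.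
- The C2'–C8'' biaryl bond is made before that by Suzuki–Miyaura coupling of an (S)-2-bromoaryl β-hydroxy amide with the luteolin 8-boronate. The C2 stereocentre is set earlier still, by asymmetric transfer hydrogenation, before the biaryl axis exists.
- The luteolin unit comes from phloroacetophenone by benzylation, iodination, Claisen–Schmidt condensation and oxidative cyclization, then borylation at C8.
- Ring order: pyranone ring of the luteolin unit first, then the biaryl bond, then ring C of the flavanone together with the attachment of ring A; the other benzene rings are bought.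

Key step: step 14

Remark on the chemistry: the C2'–C8'' biaryl axis carries four ortho substituents and is not defined in the target structure, so all compounds from the biaryl coupling onward are treated as atropisomer mixtures of constant (2S) configuration and no control of the axis is attempted.

**Step 1**
Reactants: 1 2-bromo-3-hydroxy-4-methoxybenzaldehyde
Product: 2 2-bromo-3,4-dihydroxybenzaldehyde
Conditions: BBr3, CH2Cl2, −78 °C → 0 °C; then H2O
Reagents that add atoms: none
Why: Lewis-acid cleavage of the aryl methyl ether (BBr3 demethylation) should free the catechol, the aldehyde and the aryl bromide being inert at low temperature.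

**Step 2**
Reactants: 2 2-bromo-3,4-dihydroxybenzaldehyde
Product: 3 3,4-bis(benzyloxy)-2-bromobenzaldehyde
Conditions: benzyl bromide, K2CO3, DMF, 60 °C
Reagents that add atoms: benzyl bromide, BrCc1ccccc1
Why: Williamson ether synthesis on both phenoxides installs the benzyl groups that are removed together in the last step.

**Step 3**
Reactants: 3 3,4-bis(benzyloxy)-2-bromobenzaldehyde; 4 4-acetylmorpholine
Product: 6 rac-3-[3,4-bis(benzyloxy)-2-bromophenyl]-3-hydroxy-1-(morpholin-4-yl)propan-1-one, via lithium enolate 5 (not isolated)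
Conditions: LiN(iPr)2, THF, −78 °C; then 3; AcOH quench
Reagents that add atoms: none
Why: Aldol addition of the preformed lithium amide enolate to the non-enolizable aldehyde; the carbinol may be racemic because it is oxidized in the next step.

**Step 4**
Reactants: 6 rac-3-[3,4-bis(benzyloxy)-2-bromophenyl]-3-hydroxy-1-(morpholin-4-yl)propan-1-one
Product: 7 1-[3,4-bis(benzyloxy)-2-bromophenyl]-3-(morpholin-4-yl)propane-1,3-dione
Conditions: Dess–Martin periodinane, CH2Cl2, 0 °C → rt
Reagents that add atoms: none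
Why: Dess–Martin oxidation of the secondary benzylic alcohol gives the β-keto amide under neutral conditions that spare benzyl ethers and the aryl bromide.

**Step 5**
Reactants: 7 1-[3,4-bis(benzyloxy)-2-bromophenyl]-3-(morpholin-4-yl)propane-1,3-dione
Product: 8 (3S)-3-[3,4-bis(benzyloxy)-2-bromophenyl]-3-hydroxy-1-(morpholin-4-yl)propan-1-one
Conditions: RuCl[(S,S)-TsDPEN](p-cymene) (cat.), HCO2H/Et3N (5:2), DMF, 35 °C
Reagents that add atoms: none
Why: Noyori asymmetric transfer hydrogenation of the aryl ketone; the (S,S)-ligand holds the aryl group against the η6-arene of the catalyst (CH/π contact) and should deliver hydride to the face that gives the (S)-carbinol, as with acetophenone and β-keto amides, so the future C2 stereocentre is set here.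

**Step 6**
Reactants: 9 1-(2,4,6-trihydroxyphenyl)ethan-1-one
Product: 10 1-[2,4-bis(benzyloxy)-6-hydroxyphenyl]ethan-1-one
Conditions: benzyl bromide (2 equiv), K2CO3, DMF, rt → 50 °C
Reagents that add atoms: benzyl bromide, BrCc1ccccc1
Why: Williamson etherification of the two more acidic phenols; the hydroxyl group hydrogen-bonded to the acetyl carbonyl should stay free, as is usual for phloroacetophenone.

**Step 7**
Reactants: 10 1-[2,4-bis(benzyloxy)-6-hydroxyphenyl]ethan-1-one
Product: 11 1-[4,6-bis(benzyloxy)-2-hydroxy-3-iodophenyl]ethan-1-one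
Conditions: benzyltrimethylammonium dichloroiodate, NaHCO3, CH2Cl2/MeOH, rt
Reagents that add atoms: benzyltrimethylammonium dichloroiodate, C[N+](C)(C)Cc1ccccc1.Cl[I-]Cl
Why: Electrophilic aromatic iodination ortho to the free phenol, the site that becomes C8 of the flavone; the corresponding dimethyl ether is known to iodinate at this position.

**Step 8**
Reactants: 11 1-[4,6-bis(benzyloxy)-2-hydroxy-3-iodophenyl]ethan-1-one; 12 3,4-bis(benzyloxy)benzaldehyde
Product: 13 (2E)-1-[4,6-bis(benzyloxy)-2-hydroxy-3-iodophenyl]-3-[3,4-bis(benzyloxy)phenyl]prop-2-en-1-one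
Conditions: KOH, EtOH/THF, rt; then dilute HCl
Reagents that add atoms: none
Why: Claisen–Schmidt condensation of the acetophenone enolate with the non-enolizable aldehyde should give the (E)-chalcone.

**Step 9**
Reactants: 13 (2E)-1-[4,6-bis(benzyloxy)-2-hydroxy-3-iodophenyl]-3-[3,4-bis(benzyloxy)phenyl]prop-2-en-1-one
Product: 14 5,7-bis(benzyloxy)-2-[3,4-bis(benzyloxy)phenyl]-8-iodo-4H-chromen-4-one
Conditions: I2 (cat.), DMSO, 130 °C
Reagents that add atoms: none
Why: Iodine-catalysed oxidative cyclization of the 2'-hydroxychalcone (oxa-Michael closure, then dehydrogenation with DMSO as terminal oxidant) closes the pyranone ring of the luteolin unit with iodine fixed at C8.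

**Step 10**
Reactants: 14 5,7-bis(benzyloxy)-2-[3,4-bis(benzyloxy)phenyl]-8-iodo-4H-chromen-4-one
Product: 15 5,7-bis(benzyloxy)-2-[3,4-bis(benzyloxy)phenyl]-8-(4,4,5,5-tetramethyl-1,3,2-dioxaborolan-2-yl)-4H-chromen-4-one
Conditions: PdCl2(MeCN)2 (cat.), SPhos, pinacolborane, Et3N, 1,4-dioxane, 80 °C
Reagents that add atoms: pinacolborane, B1OC(C)(C)C(C)(C)O1
Why: Palladium-catalysed borylation of the aryl iodide with pinacolborane (Miyaura-type borylation); the bulky SPhos ligand on zerovalent palladium suits doubly ortho-substituted, electron-rich halides.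

**Step 11**
Reactants: 8 (3S)-3-[3,4-bis(benzyloxy)-2-bromophenyl]-3-hydroxy-1-(morpholin-4-yl)propan-1-one; 15 5,7-bis(benzyloxy)-2-[3,4-bis(benzyloxy)phenyl]-8-(4,4,5,5-tetramethyl-1,3,2-dioxaborolan-2-yl)-4H-chromen-4-one
Product: 16 (3S)-3-{3,4-bis(benzyloxy)-2-[5,7-bis(benzyloxy)-2-(3,4-bis(benzyloxy)phenyl)-4-oxo-4H-chromen-8-yl]phenyl}-3-hydroxy-1-(morpholin-4-yl)propan-1-one (atropisomer mixture)
Conditions: Pd(OAc)2 (cat.), SPhos, K3PO4, toluene/H2O (10:1), 100 °C
Reagents that add atoms: none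
Why: Suzuki–Miyaura coupling forms the C2'–C8'' biaryl bond; the Pd(OAc)2/SPhos system is the established choice for tetra-ortho-substituted biaryls and 2,6-dioxygenated boronates, and the phosphate base should leave the β-hydroxy amide and its stereocentre untouched.

**Step 12**
Reactants: 17 3,5-bis(benzyloxy)phenol
Product: 18 3,5-bis(benzyloxy)-2-bromophenol
Conditions: N-bromosuccinimide (1 equiv), CH2Cl2, −78 °C → rt
Reagents that add atoms: N-bromosuccinimide, O=C1CCC(=O)N1Br
Why: Electrophilic aromatic bromination at low temperature should go ortho to the free hydroxyl group, the site between the two benzyloxy groups being the more hindered one.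

**Step 13**
Reactants: 18 3,5-bis(benzyloxy)-2-bromophenol
Product: 21 3,5-bis(benzyloxy)-2-(trimethylsilyl)phenyl trifluoromethanesulfonate, via trimethylsilyl ether 19 (not isolated), via lithium phenolate 20 (not isolated)
Conditions: hexamethyldisilazane, THF, 70 °C, then evaporate; n-BuLi, THF, −100 → −78 °C; Tf2O, −78 °C → rt
Reagents that add atoms: hexamethyldisilazane, C[Si](C)(C)N[Si](C)(C)C; trifluoromethanesulfonic anhydride, O=S(=O)(OS(=O)(=O)C(F)(F)F)C(F)(F)F
Why: Standard one-pot route to ortho-silylaryl triflates: O-silylation, bromine–lithium exchange followed by 1,3-O-to-C silyl migration (retro-Brook rearrangement), and O-triflation of the resulting phenolate.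

**Step 14**
Reactants: 16 (3S)-3-{3,4-bis(benzyloxy)-2-[5,7-bis(benzyloxy)-2-(3,4-bis(benzyloxy)phenyl)-4-oxo-4H-chromen-8-yl]phenyl}-3-hydroxy-1-(morpholin-4-yl)propan-1-one; 21 3,5-bis(benzyloxy)-2-(trimethylsilyl)phenyl trifluoromethanesulfonate
Product: 25 (2S)-5,7-bis(benzyloxy)-2-{3,4-bis(benzyloxy)-2-[5,7-bis(benzyloxy)-2-(3,4-bis(benzyloxy)phenyl)-4-oxo-4H-chromen-8-yl]phenyl}-2,3-dihydro-4H-chromen-4-one, via potassium alkoxide 22 (not isolated), via aryne 23 (not isolated), via hemiaminal alkoxide 24 (not isolated)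
Conditions: KH (1.05 equiv), 18-crown-6, THF, 0 °C; then CsF and slow addition of 21 (1.6 equiv), 0 °C → rt; AcOH quench at −20 °C, cold aqueous wash
Reagents that add atoms: none
Why: Proposed new method: fluoride-induced 1,2-elimination of 21 releases aryne 23, whose carbon remote from the flanking benzyloxy group (the future C8a) is attacked by potassium alkoxide 22 to form the O1–C8a aryl ether bond, and the aryl anion that develops at the future C4a, next to the C5 oxygen, adds to the morpholine amide carbonyl placed 1,3 to the alkoxide and so closes ring C as hemiaminal alkoxide 24, which gives the C4 ketone only on the acidic quench. The closest known reaction types are the fluoride-mediated annulation of arynes with salicylate esters to xanthones (O-arylation, then intramolecular acyl substitution) and the acyl-alkylation of arynes, including that of this same 3,5-bis(benzyloxy)benzyne; what is new is a β-oxido tertiary amide as the partner that spans the two aryne carbons. Ring C is closed by a formal [4+2] annulation, the O1–C8a bond by nucleophilic addition to the aryne and the C4–C4a bond by 6-exo-trig attack of the aryl anion on the amide. No lasting stereocentre is created (C4 of 24 is lost on collapse to the ketone), and C2 keeps the (S) configuration from step 5 because none of its bonds is made or broken. The step needs regioselective O-attack, secured by the benzyloxy group flanking the aryne, which directs nucleophiles to the remote aryne carbon; acyl capture ahead of protonation, secured by the preformed alkoxide, aprotic THF and the six-membered transition state; and freedom from epimerization, secured because no enolizable ketone exists while the medium is basic and because an amide aldolate resists both retro-aldol cleavage and elimination.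

**Step 15**
Reactants: 25 (2S)-5,7-bis(benzyloxy)-2-{3,4-bis(benzyloxy)-2-[5,7-bis(benzyloxy)-2-(3,4-bis(benzyloxy)phenyl)-4-oxo-4H-chromen-8-yl]phenyl}-2,3-dihydro-4H-chromen-4-one
Product: 26 (2S)-2-{2-[2-(3,4-dihydroxyphenyl)-5,7-dihydroxy-4-oxo-4H-chromen-8-yl]-3,4-dihydroxyphenyl}-5,7-dihydroxy-2,3-dihydro-4H-chromen-4-one
Conditions: H2 (1 atm), Pd(OH)2/C, THF/MeOH (1:1), rt
Reagents that add atoms: none
Why: Catalytic hydrogenolysis of the eight benzyl ethers under neutral conditions should leave the acid- and base-sensitive C2 stereocentre and the flavone ring untouched.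

**Compound list**
1 | 2-bromo-3-hydroxy-4-methoxybenzaldehyde | O=Cc1ccc(OC)c(O)c1Br | starting material
2 | 2-bromo-3,4-dihydroxybenzaldehyde | O=Cc1ccc(O)c(O)c1Br | intermediate
3 | 3,4-bis(benzyloxy)-2-bromobenzaldehyde | O=Cc1ccc(OCc2ccccc2)c(OCc2ccccc2)c1Br | intermediate
4 | 4-acetylmorpholine | CC(=O)N1CCOCC1 | starting material
5 | lithium enolate of 4-acetylmorpholine | [Li+].[O-]C(=C)N1CCOCC1 | intermediate (not isolated)
6 | rac-3-[3,4-bis(benzyloxy)-2-bromophenyl]-3-hydroxy-1-(morpholin-4-yl)propan-1-one | O=C(CC(O)c1ccc(OCc2ccccc2)c(OCc2ccccc2)c1Br)N1CCOCC1 | intermediate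
7 | 1-[3,4-bis(benzyloxy)-2-bromophenyl]-3-(morpholin-4-yl)propane-1,3-dione | O=C(CC(=O)c1ccc(OCc2ccccc2)c(OCc2ccccc2)c1Br)N1CCOCC1 | intermediate
8 | (3S)-3-[3,4-bis(benzyloxy)-2-bromophenyl]-3-hydroxy-1-(morpholin-4-yl)propan-1-one | O=C(N1CCOCC1)C[C@@H](c1ccc(OCc2ccccc2)c(OCc2ccccc2)c1Br)O | intermediate
9 | 1-(2,4,6-trihydroxyphenyl)ethan-1-one | CC(=O)c1c(O)cc(O)cc1O | starting material
10 | 1-[2,4-bis(benzyloxy)-6-hydroxyphenyl]ethan-1-one | CC(=O)c1c(O)cc(OCc2ccccc2)cc1OCc1ccccc1 | intermediate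
11 | 1-[4,6-bis(benzyloxy)-2-hydroxy-3-iodophenyl]ethan-1-one | CC(=O)c1c(O)c(I)c(OCc2ccccc2)cc1OCc1ccccc1 | intermediate
12 | 3,4-bis(benzyloxy)benzaldehyde | O=Cc1ccc(OCc2ccccc2)c(OCc2ccccc2)c1 | starting material
13 | (2E)-1-[4,6-bis(benzyloxy)-2-hydroxy-3-iodophenyl]-3-[3,4-bis(benzyloxy)phenyl]prop-2-en-1-one | O=C(/C=C/c1ccc(OCc2ccccc2)c(OCc2ccccc2)c1)c1c(O)c(I)c(OCc2ccccc2)cc1OCc1ccccc1 | intermediate
14 | 5,7-bis(benzyloxy)-2-[3,4-bis(benzyloxy)phenyl]-8-iodo-4H-chromen-4-one | O=c1cc(-c2ccc(OCc3ccccc3)c(OCc3ccccc3)c2)oc2c(I)c(OCc3ccccc3)cc(OCc3ccccc3)c12 | intermediate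
15 | 5,7-bis(benzyloxy)-2-[3,4-bis(benzyloxy)phenyl]-8-(4,4,5,5-tetramethyl-1,3,2-dioxaborolan-2-yl)-4H-chromen-4-one | O=c1cc(-c2ccc(OCc3ccccc3)c(OCc3ccccc3)c2)oc2c(B3OC(C)(C)C(C)(C)O3)c(OCc3ccccc3)cc(OCc3ccccc3)c12 | intermediate
16 | (3S)-3-{3,4-bis(benzyloxy)-2-[5,7-bis(benzyloxy)-2-(3,4-bis(benzyloxy)phenyl)-4-oxo-4H-chromen-8-yl]phenyl}-3-hydroxy-1-(morpholin-4-yl)propan-1-one | O=C(N1CCOCC1)C[C@@H](c1ccc(OCc2ccccc2)c(OCc2ccccc2)c1-c1c(OCc2ccccc2)cc(OCc2ccccc2)c2c(=O)cc(-c3ccc(OCc4ccccc4)c(OCc4ccccc4)c3)oc12)O | intermediate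
17 | 3,5-bis(benzyloxy)phenol | Oc1cc(OCc2ccccc2)cc(OCc2ccccc2)c1 | starting material
18 | 3,5-bis(benzyloxy)-2-bromophenol | Oc1cc(OCc2ccccc2)cc(OCc2ccccc2)c1Br | intermediate
19 | [3,5-bis(benzyloxy)-2-bromophenoxy]trimethylsilane | C[Si](C)(C)Oc1cc(OCc2ccccc2)cc(OCc2ccccc2)c1Br | intermediate (not isolated)
20 | lithium 3,5-bis(benzyloxy)-2-(trimethylsilyl)phenolate | [Li+].[O-]c1cc(OCc2ccccc2)cc(OCc2ccccc2)c1[Si](C)(C)C | intermediate (not isolated)
21 | 3,5-bis(benzyloxy)-2-(trimethylsilyl)phenyl trifluoromethanesulfonate | C[Si](C)(C)c1c(OS(=O)(=O)C(F)(F)F)cc(OCc2ccccc2)cc1OCc1ccccc1 | intermediate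
22 | potassium alkoxide of 16 | O=C(N1CCOCC1)C[C@@H](c1ccc(OCc2ccccc2)c(OCc2ccccc2)c1-c1c(OCc2ccccc2)cc(OCc2ccccc2)c2c(=O)cc(-c3ccc(OCc4ccccc4)c(OCc4ccccc4)c3)oc12)[O-].[K+] | intermediate (not isolated)
23 | 3,5-bis(benzyloxy)benzyne (1,2-didehydro-3,5-bis(benzyloxy)benzene) | C1#CC(OCc2ccccc2)=CC(OCc2ccccc2)=C1 | intermediate (not isolated)
24 | potassium (2S)-5,7-bis(benzyloxy)-2-{3,4-bis(benzyloxy)-2-[5,7-bis(benzyloxy)-2-(3,4-bis(benzyloxy)phenyl)-4-oxo-4H-chromen-8-yl]phenyl}-4-(morpholin-4-yl)-3,4-dihydro-2H-chromen-4-olate (C4 epimer mixture) | [K+].[O-]C1(N2CCOCC2)C[C@@H](c2ccc(OCc3ccccc3)c(OCc3ccccc3)c2-c2c(OCc3ccccc3)cc(OCc3ccccc3)c3c(=O)cc(-c4ccc(OCc5ccccc5)c(OCc5ccccc5)c4)oc23)Oc2cc(OCc3ccccc3)cc(OCc3ccccc3)c21 | intermediate (not isolated)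
25 | (2S)-5,7-bis(benzyloxy)-2-{3,4-bis(benzyloxy)-2-[5,7-bis(benzyloxy)-2-(3,4-bis(benzyloxy)phenyl)-4-oxo-4H-chromen-8-yl]phenyl}-2,3-dihydro-4H-chromen-4-one | O=C1C[C@@H](c2ccc(OCc3ccccc3)c(OCc3ccccc3)c2-c2c(OCc3ccccc3)cc(OCc3ccccc3)c3c(=O)cc(-c4ccc(OCc5ccccc5)c(OCc5ccccc5)c4)oc23)Oc2cc(OCc3ccccc3)cc(OCc3ccccc3)c21 | intermediate
26 | (2S)-2-{2-[2-(3,4-dihydroxyphenyl)-5,7-dihydroxy-4-oxo-4H-chromen-8-yl]-3,4-dihydroxyphenyl}-5,7-dihydroxy-2,3-dihydro-4H-chromen-4-one | O=C1C[C@@H](c2ccc(O)c(O)c2-c2c(O)cc(O)c3c(=O)cc(-c4ccc(O)c(O)c4)oc23)Oc2cc(O)cc(O)c21 | target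

**Step count and risks**
Total step count: 15. Longest linear sequence: 8 steps (steps 6–11, 14, 15; the branch through steps 1–5, 11, 14, 15 is equally long).

Steps most likely to fail:

1. Step 14 (proposed new method).
   - What may go wrong: protonation of the aryl anion before it reaches the amide, which would leave an uncyclized aryl ether; O-silylation of the alkoxide by the aryne precursor faster than fluoride can turn it over; alkoxide addition with the reverse regiochemistry; or collapse of the hemiaminal while base is still present, followed by ring opening and epimerization at C2.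
   - Fallback (known chemistry, classical chalcone route with resolution): it sets out from 3 and 15. Suzuki–Miyaura coupling under the conditions of step 11 should give the biaryl aldehyde F1. Claisen–Schmidt condensation of F1 with acetophenone 10 (KOH, EtOH/THF) should give the 2'-hydroxychalcone F2. NaOAc in refluxing EtOH should close ring C by oxa-Michael addition to the racemic flavanone F3. Preparative HPLC on a chiral stationary phase removes the (2R)-enantiomer F4 and returns the route at 25.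

2. Step 11.
   - What may go wrong: protodeboronation of the 2,6-dioxygenated boronate outrunning transmetalation at two doubly ortho-substituted centres, and oxidation of the free carbinol by β-hydride elimination from a palladium alkoxide.
   - Fallback (organozinc instead of boron, carbinol masked): it sets out from 8 and 14. Silylation of 8 (TBSCl, imidazole, DMF) gives the silyl ether F5. Zinc insertion into iodide 14 (Zn dust, LiCl, THF) gives the arylzinc iodide F6. Negishi coupling of F5 with F6 (Pd(OAc)2, SPhos, THF/NMP, 70 °C) should give the coupled silyl ether F7. TBAF buffered with AcOH removes the silyl group and returns the route at 16.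

3. Step 15.
   - What may go wrong: over-reduction (hydrogenolysis of the benzylic C2–O1 bond, saturation of the flavone C2–C3 double bond, reduction of the C4 ketone), incomplete removal of the eight benzyl groups, or catalyst poisoning by the catechols formed.
   - Fallback (non-reductive debenzylation): it sets out from 25 and uses BCl3 with pentamethylbenzene as benzyl-cation scavenger in CH2Cl2 at −78 °C, returning directly at 26. It forms no compound outside the compound list (F0).

**Further compounds**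
F1 | step 14 | 3,4-bis(benzyloxy)-2-[5,7-bis(benzyloxy)-2-(3,4-bis(benzyloxy)phenyl)-4-oxo-4H-chromen-8-yl]benzaldehyde | O=Cc1ccc(OCc2ccccc2)c(OCc2ccccc2)c1-c1c(OCc2ccccc2)cc(OCc2ccccc2)c2c(=O)cc(-c3ccc(OCc4ccccc4)c(OCc4ccccc4)c3)oc12
F2 | step 14 | (2E)-1-[2,4-bis(benzyloxy)-6-hydroxyphenyl]-3-{3,4-bis(benzyloxy)-2-[5,7-bis(benzyloxy)-2-(3,4-bis(benzyloxy)phenyl)-4-oxo-4H-chromen-8-yl]phenyl}prop-2-en-1-one | O=C(/C=C/c1ccc(OCc2ccccc2)c(OCc2ccccc2)c1-c1c(OCc2ccccc2)cc(OCc2ccccc2)c2c(=O)cc(-c3ccc(OCc4ccccc4)c(OCc4ccccc4)c3)oc12)c1c(O)cc(OCc2ccccc2)cc1OCc1ccccc1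
F3 | step 14 | rac-5,7-bis(benzyloxy)-2-{3,4-bis(benzyloxy)-2-[5,7-bis(benzyloxy)-2-(3,4-bis(benzyloxy)phenyl)-4-oxo-4H-chromen-8-yl]phenyl}-2,3-dihydro-4H-chromen-4-one | O=C1CC(c2ccc(OCc3ccccc3)c(OCc3ccccc3)c2-c2c(OCc3ccccc3)cc(OCc3ccccc3)c3c(=O)cc(-c4ccc(OCc5ccccc5)c(OCc5ccccc5)c4)oc23)Oc2cc(OCc3ccccc3)cc(OCc3ccccc3)c21
F4 | step 14 | (2R)-5,7-bis(benzyloxy)-2-{3,4-bis(benzyloxy)-2-[5,7-bis(benzyloxy)-2-(3,4-bis(benzyloxy)phenyl)-4-oxo-4H-chromen-8-yl]phenyl}-2,3-dihydro-4H-chromen-4-one | O=C1C[C@H](c2ccc(OCc3ccccc3)c(OCc3ccccc3)c2-c2c(OCc3ccccc3)cc(OCc3ccccc3)c3c(=O)cc(-c4ccc(OCc5ccccc5)c(OCc5ccccc5)c4)oc23)Oc2cc(OCc3ccccc3)cc(OCc3ccccc3)c21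
F5 | step 11 | (3S)-3-[3,4-bis(benzyloxy)-2-bromophenyl]-3-[(tert-butyldimethylsilyl)oxy]-1-(morpholin-4-yl)propan-1-one | O=C(N1CCOCC1)C[C@@H](c1ccc(OCc2ccccc2)c(OCc2ccccc2)c1Br)O[Si](C)(C)C(C)(C)C
F6 | step 11 | {5,7-bis(benzyloxy)-2-[3,4-bis(benzyloxy)phenyl]-4-oxo-4H-chromen-8-yl}zinc iodide | I[Zn]c1c(OCc2ccccc2)cc(OCc2ccccc2)c2c(=O)cc(-c3ccc(OCc4ccccc4)c(OCc4ccccc4)c3)oc12
F7 | step 11 | (3S)-3-{3,4-bis(benzyloxy)-2-[5,7-bis(benzyloxy)-2-(3,4-bis(benzyloxy)phenyl)-4-oxo-4H-chromen-8-yl]phenyl}-3-[(tert-butyldimethylsilyl)oxy]-1-(morpholin-4-yl)propan-1-one | O=C(N1CCOCC1)C[C@@H](c1ccc(OCc2ccccc2)c(OCc2ccccc2)c1-c1c(OCc2ccccc2)cc(OCc2ccccc2)c2c(=O)cc(-c3ccc(OCc4ccccc4)c(OCc4ccccc4)c3)oc12)O[Si](C)(C)C(C)(C)C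
F0 | step 15 | none | none
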